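**Assumption:** the target SMILES has no stereocentre and no descriptor for the hindered aryl–chromone axis, so no stereocontrol is applied (racemic at that axis if it is configurationally stable).

## Retrosynthetic overview

1. Target ⇐ hexa-O-alkyl biflavone by one BCl3 step that frees the two peri (5-O) methyl ethers and one isopropyl ether.
2. Ring C of flavone unit 1 (the 4-methoxyphenyl flavone) ⇐ I2/DMSO oxidative cyclisation of a 2'-hydroxychalcone. The key C–C bond of that chalcone comes from an intermolecular Claisen–Schmidt aldol condensation of an aryl methyl ketone (already carrying flavone unit 2) with 4-methoxybenzaldehyde.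
3. The acetyl group ⇐ Fries-type acetylation ortho to the single phenol of a symmetric 4-hydroxy-2,6-dimethoxyphenyl ring. This fixes the 6-linkage (not 8) without a regiochemical choice.
4. Ring C of flavone unit 2 (the 2,3-diarylchromone, formed first) ⇐ Baker–Venkataraman rearrangement and cyclodehydration of a deoxybenzoin, itself from Friedel–Crafts acylation of 3,5-dimethoxyphenol with an arylacetic acid.
5. Arylacetic acid ⇐ one-carbon homologation of 4-hydroxy-2,6-dimethoxybenzaldehyde (phenol masked as a deactivating tosylate).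

## Route

Step 1
Reactants: 1 4-hydroxy-2,6-dimethoxybenzaldehyde
Product: 2 4-formyl-3,5-dimethoxyphenyl 4-methylbenzenesulfonate
Conditions: TsCl (1.2 equiv), Et3N, DMAP (cat.), CH2Cl2, 0 °C to rt
Reagents that add atoms: p-toluenesulfonyl chloride, Cc1ccc(cc1)S(Cl)(=O)=O
Why: O-sulfonylation of the only phenol protects the oxygen that later becomes O1 of flavone unit 1, and the electron-withdrawing tosylate deactivates this ring against self-acylation in step 5.

Step 2
Reactants: 2 4-formyl-3,5-dimethoxyphenyl 4-methylbenzenesulfonate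
Product: 3 3,5-dimethoxy-4-(2-methoxyethenyl)phenyl 4-methylbenzenesulfonate (E/Z mixture)
Conditions: [Ph3PCH2OMe]Cl (1.4 equiv), NaN(SiMe3)2 (1.35 equiv), THF, 0 °C; then 2, 0 °C to rt
Reagents that add atoms: (methoxymethyl)triphenylphosphonium chloride, COC[P+](c1ccccc1)(c1ccccc1)c1ccccc1.[Cl-]
Why: Wittig olefination with the reactive non-stabilised methoxymethyl ylide homologates even this hindered aldehyde; the alkene geometry is irrelevant and the aryl tosylate is inert to the ylide at 0 °C.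

Step 3
Reactants: 3 3,5-dimethoxy-4-(2-methoxyethenyl)phenyl 4-methylbenzenesulfonate (E/Z mixture)
Product: 4 3,5-dimethoxy-4-(2-oxoethyl)phenyl 4-methylbenzenesulfonate
Conditions: 2 M aq. HCl, THF, 50 °C
Reagents that add atoms: water, O
Why: Acid-catalysed enol ether hydrolysis (C-protonation then loss of methanol from the hemiacetal) gives the arylacetaldehyde, which is used at once.

Step 4
Reactants: 4 3,5-dimethoxy-4-(2-oxoethyl)phenyl 4-methylbenzenesulfonate
Product: 5 [2,6-dimethoxy-4-(tosyloxy)phenyl]acetic acid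
Conditions: NaClO2, NaH2PO4, 2-methyl-2-butene, t-BuOH/H2O, 0 °C to rt
Reagents that add atoms: sodium chlorite, [Na+].[O-]Cl=O
Why: Pinnick oxidation takes the aldehyde to the acid under mild buffered conditions, with 2-methyl-2-butene trapping HOCl so the arene is not chlorinated.

Step 5
Reactants: 5 [2,6-dimethoxy-4-(tosyloxy)phenyl]acetic acid; 6 3,5-dimethoxyphenol
Product: 7 4-[2-(2-hydroxy-4,6-dimethoxyphenyl)-2-oxoethyl]-3,5-dimethoxyphenyl 4-methylbenzenesulfonate
Conditions: BF3·OEt2 (solvent), 6 (1.3 equiv), 80 °C, 2 h; then aq. NaOAc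
Reagents that add atoms: none
Why: BF3-promoted Friedel–Crafts acylation ortho to the OH of the very nucleophilic phenol is the standard deoxybenzoin construction of isoflavonoid chemistry; the tosylated ring of 5 is too deactivated to compete and the ortho-hydroxy ketone formed resists a second acylation.

Step 6
Reactants: 7 4-[2-(2-hydroxy-4,6-dimethoxyphenyl)-2-oxoethyl]-3,5-dimethoxyphenyl 4-methylbenzenesulfonate; 8 4-(propan-2-yloxy)benzoyl chloride
Product: 9 2-{[2,6-dimethoxy-4-(tosyloxy)phenyl]acetyl}-3,5-dimethoxyphenyl 4-(propan-2-yloxy)benzoate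
Conditions: 8 (1.2 equiv), pyridine, DMAP (cat.), rt
Reagents that add atoms: none
Why: DMAP-catalysed O-aroylation of the phenol installs the aroyl group that will be transferred to carbon; its isopropyl ether survives all later acid and base steps yet is cleaved by BCl3 at the end.

Step 7
Reactants: 9 2-{[2,6-dimethoxy-4-(tosyloxy)phenyl]acetyl}-3,5-dimethoxyphenyl 4-(propan-2-yloxy)benzoate
Product: 11 4-{5,7-dimethoxy-4-oxo-2-[4-(propan-2-yloxy)phenyl]-4H-chromen-3-yl}-3,5-dimethoxyphenyl 4-methylbenzenesulfonate, via 1,3-diketone 10 (not isolated)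
Conditions: LiN(SiMe3)2 (2.5 equiv), THF, −78 to 0 °C; AcOH quench, concentrate; then AcOH, H2SO4 (cat.), 90 °C
Reagents that add atoms: none
Why: Baker–Venkataraman rearrangement (the benzylic ketone enolate takes the aroyl group through a six-membered transition state) followed by acid cyclodehydration closes ring C of flavone unit 2 as the 2,3-diarylchromone; the non-nucleophilic amide base spares the tosylate.

Step 8
Reactants: 11 4-{5,7-dimethoxy-4-oxo-2-[4-(propan-2-yloxy)phenyl]-4H-chromen-3-yl}-3,5-dimethoxyphenyl 4-methylbenzenesulfonate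
Product: 12 3-(4-hydroxy-2,6-dimethoxyphenyl)-5,7-dimethoxy-2-[4-(propan-2-yloxy)phenyl]-4H-chromen-4-one
Conditions: KOH (5 equiv), MeOH/THF 1:1, 55 °C; then aq. NH4Cl
Reagents that add atoms: none
Why: Alkaline S–O cleavage of the aryl sulfonate (a detosylation long used in flavonoid chemistry) frees the phenol, while the orthogonal 2,6-dimethoxyaryl group at C3 shields C2 of the chromone from hydroxide addition.

Step 9
Reactants: 12 3-(4-hydroxy-2,6-dimethoxyphenyl)-5,7-dimethoxy-2-[4-(propan-2-yloxy)phenyl]-4H-chromen-4-one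
Product: 14 3-(3-acetyl-4-hydroxy-2,6-dimethoxyphenyl)-5,7-dimethoxy-2-[4-(propan-2-yloxy)phenyl]-4H-chromen-4-one, via aryl acetate 13 (not isolated)
Conditions: Ac2O (2 equiv), BF3·OEt2 (solvent), rt, 16 h; then aq. NaOAc/EtOH, 60 °C
Reagents that add atoms: acetic anhydride, CC(=O)OC(C)=O
Why: O-acetylation and BF3-promoted Fries rearrangement place the acetyl ortho to the phenol on the most electron-rich ring; the two ortho positions are equivalent, so one regioisomer forms, and the only free OH next to the acetyl is the one para to the chromonyl group.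

Step 10
Reactants: 14 3-(3-acetyl-4-hydroxy-2,6-dimethoxyphenyl)-5,7-dimethoxy-2-[4-(propan-2-yloxy)phenyl]-4H-chromen-4-one; 15 4-methoxybenzaldehyde
Product: 17 3-{4-hydroxy-2,6-dimethoxy-3-[(2E)-3-(4-methoxyphenyl)prop-2-enoyl]phenyl}-5,7-dimethoxy-2-[4-(propan-2-yloxy)phenyl]-4H-chromen-4-one, via aldol adduct 16 (not isolated)
Conditions: 15 (1.5 equiv), KOH (50% aq., 10 equiv), EtOH, rt, 36 h; then 1 M HCl to pH 4
Reagents that add atoms: none
Why: Intermolecular Claisen–Schmidt aldol condensation of the methyl ketone enolate with the non-enolisable aldehyde forms the key C–C bond (future C2–C3 of flavone unit 1), and E1cB dehydration of the racemic aldol gives only the E-chalcone.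

Step 11
Reactants: 17 3-{4-hydroxy-2,6-dimethoxy-3-[(2E)-3-(4-methoxyphenyl)prop-2-enoyl]phenyl}-5,7-dimethoxy-2-[4-(propan-2-yloxy)phenyl]-4H-chromen-4-one
Product: 19 6-{5,7-dimethoxy-4-oxo-2-[4-(propan-2-yloxy)phenyl]-4H-chromen-3-yl}-5,7-dimethoxy-2-(4-methoxyphenyl)-4H-chromen-4-one, via flavanone 18 (not isolated)
Conditions: I2 (10 mol %), DMSO, 130 °C, 3 h; aq. Na2S2O3 wash
Reagents that add atoms: none
Why: I2/DMSO oxidative cyclisation (oxa-Michael closure to the racemic flavanone, then iodination–elimination with DMSO as terminal oxidant) gives the flavone; only one free OH flanks the enone, so ring closure can only give the 6-linked isomer.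

Step 12
Reactants: 19 6-{5,7-dimethoxy-4-oxo-2-[4-(propan-2-yloxy)phenyl]-4H-chromen-3-yl}-5,7-dimethoxy-2-(4-methoxyphenyl)-4H-chromen-4-one
Product: 20 stephaflavone B
Conditions: BCl3 (1 M in CH2Cl2, 8 equiv), CH2Cl2, −78 °C to rt; then H2O/1 M HCl
Reagents that add atoms: none
Why: BCl3 cleaves aryl methyl ethers only where a peri carbonyl chelates boron (both 5-OMe groups) and cleaves the isopropyl ether by an SN1-type path, leaving the three non-chelated methyl ethers (7, 7'', 4''') untouched.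

## Compound list

1 | 4-hydroxy-2,6-dimethoxybenzaldehyde | O=Cc1c(OC)cc(O)cc1OC | starting material
2 | 4-formyl-3,5-dimethoxyphenyl 4-methylbenzenesulfonate | O=Cc1c(OC)cc(OS(=O)(=O)c2ccc(C)cc2)cc1OC | intermediate
3 | 3,5-dimethoxy-4-(2-methoxyethenyl)phenyl 4-methylbenzenesulfonate (E/Z mixture, geometry not defined) | COC=Cc1c(OC)cc(OS(=O)(=O)c2ccc(C)cc2)cc1OC | intermediate
4 | 3,5-dimethoxy-4-(2-oxoethyl)phenyl 4-methylbenzenesulfonate | O=CCc1c(OC)cc(OS(=O)(=O)c2ccc(C)cc2)cc1OC | intermediate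
5 | [2,6-dimethoxy-4-(tosyloxy)phenyl]acetic acid | OC(=O)Cc1c(OC)cc(OS(=O)(=O)c2ccc(C)cc2)cc1OC | intermediate
6 | 3,5-dimethoxyphenol | COc1cc(O)cc(OC)c1 | starting material
7 | 4-[2-(2-hydroxy-4,6-dimethoxyphenyl)-2-oxoethyl]-3,5-dimethoxyphenyl 4-methylbenzenesulfonate (deoxybenzoin) | COc1cc(O)c(C(=O)Cc2c(OC)cc(OS(=O)(=O)c3ccc(C)cc3)cc2OC)c(OC)c1 | intermediate
8 | 4-(propan-2-yloxy)benzoyl chloride | CC(C)Oc1ccc(cc1)C(Cl)=O | starting material
9 | 2-{[2,6-dimethoxy-4-(tosyloxy)phenyl]acetyl}-3,5-dimethoxyphenyl 4-(propan-2-yloxy)benzoate | COc1cc(OC(=O)c2ccc(OC(C)C)cc2)c(C(=O)Cc2c(OC)cc(OS(=O)(=O)c3ccc(C)cc3)cc2OC)c(OC)c1 | intermediate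
10 | 1-(2-hydroxy-4,6-dimethoxyphenyl)-2-[2,6-dimethoxy-4-(tosyloxy)phenyl]-3-[4-(propan-2-yloxy)phenyl]propane-1,3-dione (racemic at C2, not isolated) | COc1cc(O)c(C(=O)C(C(=O)c2ccc(OC(C)C)cc2)c2c(OC)cc(OS(=O)(=O)c3ccc(C)cc3)cc2OC)c(OC)c1 | intermediate
11 | 4-{5,7-dimethoxy-4-oxo-2-[4-(propan-2-yloxy)phenyl]-4H-chromen-3-yl}-3,5-dimethoxyphenyl 4-methylbenzenesulfonate | COc1cc(OC)c2c(c1)oc(-c1ccc(OC(C)C)cc1)c(-c1c(OC)cc(OS(=O)(=O)c3ccc(C)cc3)cc1OC)c2=O | intermediate
12 | 3-(4-hydroxy-2,6-dimethoxyphenyl)-5,7-dimethoxy-2-[4-(propan-2-yloxy)phenyl]-4H-chromen-4-one | COc1cc(OC)c2c(c1)oc(-c1ccc(OC(C)C)cc1)c(-c1c(OC)cc(O)cc1OC)c2=O | intermediate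
13 | 4-{5,7-dimethoxy-4-oxo-2-[4-(propan-2-yloxy)phenyl]-4H-chromen-3-yl}-3,5-dimethoxyphenyl acetate (not isolated) | COc1cc(OC)c2c(c1)oc(-c1ccc(OC(C)C)cc1)c(-c1c(OC)cc(OC(C)=O)cc1OC)c2=O | intermediate
14 | 3-(3-acetyl-4-hydroxy-2,6-dimethoxyphenyl)-5,7-dimethoxy-2-[4-(propan-2-yloxy)phenyl]-4H-chromen-4-one | COc1cc(OC)c2c(c1)oc(-c1ccc(OC(C)C)cc1)c(-c1c(OC)cc(O)c(C(C)=O)c1OC)c2=O | intermediate
15 | 4-methoxybenzaldehyde | COc1ccc(C=O)cc1 | starting material
16 | 3-{4-hydroxy-3-[3-hydroxy-3-(4-methoxyphenyl)propanoyl]-2,6-dimethoxyphenyl}-5,7-dimethoxy-2-[4-(propan-2-yloxy)phenyl]-4H-chromen-4-one (racemic aldol, not isolated) | COc1ccc(C(O)CC(=O)c2c(O)cc(OC)c(-c3c(-c4ccc(OC(C)C)cc4)oc4cc(OC)cc(OC)c4c3=O)c2OC)cc1 | intermediate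
17 | 3-{4-hydroxy-2,6-dimethoxy-3-[(2E)-3-(4-methoxyphenyl)prop-2-enoyl]phenyl}-5,7-dimethoxy-2-[4-(propan-2-yloxy)phenyl]-4H-chromen-4-one | COc1ccc(/C=C/C(=O)c2c(O)cc(OC)c(-c3c(-c4ccc(OC(C)C)cc4)oc4cc(OC)cc(OC)c4c3=O)c2OC)cc1 | intermediate
18 | 6-{5,7-dimethoxy-4-oxo-2-[4-(propan-2-yloxy)phenyl]-4H-chromen-3-yl}-5,7-dimethoxy-2-(4-methoxyphenyl)-2,3-dihydro-4H-chromen-4-one (racemic flavanone, not isolated) | COc1ccc(C2CC(=O)c3c(OC)c(-c4c(-c5ccc(OC(C)C)cc5)oc5cc(OC)cc(OC)c5c4=O)c(OC)cc3O2)cc1 | intermediate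
19 | 6-{5,7-dimethoxy-4-oxo-2-[4-(propan-2-yloxy)phenyl]-4H-chromen-3-yl}-5,7-dimethoxy-2-(4-methoxyphenyl)-4H-chromen-4-one | COc1ccc(-c2cc(=O)c3c(OC)c(-c4c(-c5ccc(OC(C)C)cc5)oc5cc(OC)cc(OC)c5c4=O)c(OC)cc3o2)cc1 | intermediate
20 | stephaflavone B: 5-hydroxy-6-[5-hydroxy-2-(4-hydroxyphenyl)-7-methoxy-4-oxo-4H-chromen-3-yl]-7-methoxy-2-(4-methoxyphenyl)-4H-chromen-4-one | COc1ccc(-c2cc(=O)c3c(O)c(-c4c(-c5ccc(O)cc5)oc5cc(OC)cc(O)c5c4=O)c(OC)cc3o2)cc1 | target

## Summary

Total step count: 12. Longest linear sequence: 12 steps (1 to 20); compounds 6, 8 and 15 are bought and added along the way.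

Three steps most likely to fail:

Step 7. The carbon that must be acylated carries a 2,6-disubstituted aryl group, so the Baker–Venkataraman transfer may be slow or stop at the enol ester. The fallback sets out from 7 and returns at 11. Deoxybenzoin 7 is condensed with 4-(propan-2-yloxy)benzaldehyde (piperidine, EtOH, reflux) in a Knoevenagel-type aldol condensation with spontaneous oxa-Michael closure. This gives 4-{5,7-dimethoxy-4-oxo-2-[4-(propan-2-yloxy)phenyl]-3,4-dihydro-2H-chromen-3-yl}-3,5-dimethoxyphenyl 4-methylbenzenesulfonate F1. F1 is dehydrogenated with DDQ in refluxing dioxane to chromone 11.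

Step 8. Warm methanolic KOH could open the chromone before the electron-rich aryl tosylate is cleaved. The fallback sets out from 7 and returns at 12. The tosylate is removed at the base-stable deoxybenzoin stage (KOH, MeOH, reflux) to give 1-(2-hydroxy-4,6-dimethoxyphenyl)-2-(4-hydroxy-2,6-dimethoxyphenyl)ethan-1-one F2. Both phenols are acylated with 8 (2.4 equiv, pyridine, DMAP) to give 4-(2-{2,4-dimethoxy-6-[4-(propan-2-yloxy)benzoyloxy]phenyl}-2-oxoethyl)-3,5-dimethoxyphenyl 4-(propan-2-yloxy)benzoate F3. LiN(SiMe3)2 in THF rearranges only the ester ortho to the ketone, giving 4-{1-(2-hydroxy-4,6-dimethoxyphenyl)-1,3-dioxo-3-[4-(propan-2-yloxy)phenyl]propan-2-yl}-3,5-dimethoxyphenyl 4-(propan-2-yloxy)benzoate F4, which is not isolated. AcOH with catalytic H2SO4 at 90 °C closes it to 4-{5,7-dimethoxy-4-oxo-2-[4-(propan-2-yloxy)phenyl]-4H-chromen-3-yl}-3,5-dimethoxyphenyl 4-(propan-2-yloxy)benzoate F5. The spare aryl ester, which has served as the phenol protecting group, is removed by K2CO3 in MeOH at rt to give 12, so the chromone never meets hot hydroxide.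

Step 10. The hindered, hydrogen-bonded ketone may condense slowly, and prolonged aqueous KOH may attack the chromone of flavone unit 2. The fallback sets out from 14 and returns at 19, skipping 17. The aldol/oxidation pair is replaced by an intermolecular Claisen acylation: the dianion of 14 (LiN(SiMe3)2, 4 equiv, THF, −78 °C) is treated with 4-methoxybenzoyl chloride. This gives 1-(6-hydroxy-2,4-dimethoxy-3-{5,7-dimethoxy-4-oxo-2-[4-(propan-2-yloxy)phenyl]-4H-chromen-3-yl}phenyl)-3-(4-methoxyphenyl)propane-1,3-dione F6. Cyclodehydration of F6 (AcOH, catalytic H2SO4, 95 °C) gives 19 already at the flavone oxidation level.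

Further compounds
F1 | step 7 | 4-{5,7-dimethoxy-4-oxo-2-[4-(propan-2-yloxy)phenyl]-3,4-dihydro-2H-chromen-3-yl}-3,5-dimethoxyphenyl 4-methylbenzenesulfonate (racemic, relative configuration not controlled, both centres removed on dehydrogenation) | COc1cc(OC)c2c(c1)OC(c1ccc(OC(C)C)cc1)C(c1c(OC)cc(OS(=O)(=O)c3ccc(C)cc3)cc1OC)C2=O
F2 | step 8 | 1-(2-hydroxy-4,6-dimethoxyphenyl)-2-(4-hydroxy-2,6-dimethoxyphenyl)ethan-1-one | COc1cc(O)c(C(=O)Cc2c(OC)cc(O)cc2OC)c(OC)c1
F3 | step 8 | 4-(2-{2,4-dimethoxy-6-[4-(propan-2-yloxy)benzoyloxy]phenyl}-2-oxoethyl)-3,5-dimethoxyphenyl 4-(propan-2-yloxy)benzoate | COc1cc(OC(=O)c2ccc(OC(C)C)cc2)c(C(=O)Cc2c(OC)cc(OC(=O)c3ccc(OC(C)C)cc3)cc2OC)c(OC)c1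
F4 | step 8 | 4-{1-(2-hydroxy-4,6-dimethoxyphenyl)-1,3-dioxo-3-[4-(propan-2-yloxy)phenyl]propan-2-yl}-3,5-dimethoxyphenyl 4-(propan-2-yloxy)benzoate (racemic, not isolated) | COc1cc(O)c(C(=O)C(C(=O)c2ccc(OC(C)C)cc2)c2c(OC)cc(OC(=O)c3ccc(OC(C)C)cc3)cc2OC)c(OC)c1
F5 | step 8 | 4-{5,7-dimethoxy-4-oxo-2-[4-(propan-2-yloxy)phenyl]-4H-chromen-3-yl}-3,5-dimethoxyphenyl 4-(propan-2-yloxy)benzoate | COc1cc(OC)c2c(c1)oc(-c1ccc(OC(C)C)cc1)c(-c1c(OC)cc(OC(=O)c3ccc(OC(C)C)cc3)cc1OC)c2=O
F6 | step 10 | 1-(6-hydroxy-2,4-dimethoxy-3-{5,7-dimethoxy-4-oxo-2-[4-(propan-2-yloxy)phenyl]-4H-chromen-3-yl}phenyl)-3-(4-methoxyphenyl)propane-1,3-dione | COc1ccc(C(=O)CC(=O)c2c(O)cc(OC)c(-c3c(-c4ccc(OC(C)C)cc4)oc4cc(OC)cc(OC)c4c3=O)c2OC)cc1
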